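All constants were set for the occasion; the result is computed.

We start from the easy step, the plain reaction of substrate with partner, and ask what it can seed in four vessels that hold the same charge.

all flasks: partner 0.280 M
- eta: substrate 0.14 M (fed, over 12.0 s); time 15 s; all but substrate at the start; substrate goes in evenly over 12.0 s, the run ends at 15 s
- beta: substrate 0.14 M; one stirred flow tank at steady state, fed with the mixture as stated, mean residence time 150 s
- theta: substrate 0.14 M; a single well-mixed tank run continuously and read at steady state, 15 s in it on average
- delta: substrate 0.14 M; time 15 s; a closed flask charged with all of it at once and left for 15 s

    substrate + partner + released group → product + 2 released group (k1 = 4.7 M⁻² s⁻¹)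
    substrate + partner → product + released group (k2 = 0.0012 M⁻¹ s⁻¹)
    substrate + released group ⇌ idle adduct A, settled at all times (K3 = 8.1 M⁻¹)
    partner + product ⇌ idle adduct B, settled at all times (K4 = 7.1 M⁻¹)

- the set-up with the highest amount of product at the outlet or at the end, in percent of the substrate put in ("none" if the first two lie within 2 percentage points) (eta / beta / theta / delta / none)
- amount of product at the outlet or at the end, in percent of the substrate put in, eta
- amount of product at the outlet or at the end, in percent of the substrate put in, beta
- amount of product at the outlet or at the end, in percent of the substrate put in, theta
- amount of product at the outlet or at the end, in percent of the substrate put in, delta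

- amounts and yields of product count idle adduct B too
- amounts and yields of released group count idle adduct A too
- the stated concentrations are those of everything mixed, before any reaction; amounts are the same in each set-up
- the feed brings no volume worth counting
- run time (eta): 15 s

In the closed flask delta, the curve of product leaves the origin as a straight line of slope 4.70 × 10⁻⁵ M s⁻¹, the rate of step 2 as charged. Each product brings one released group, and at the charged substrate a share 46.9% of that group stays free, the rest sitting in idle adduct A, its resting state. The free part enters step 1, which is autocatalysis, so we count the growth lifetime, the time in which released group grows by a factor e while substrate and partner stand as charged: one plus K3 times c(substrate), over k1 times c(substrate) times c(partner), 11.6 s. In delta the knee, where step 1 overtakes step 2, comes by our reckoning after ln(2) lifetimes, at 8.04 s, with product at 0.389%. Beyond it the curve bends upward, and delta's 15 s are 1.29 lifetimes, which we reckon gives 1.03%. Delta's curve can level off no higher than the charge of substrate, the limiting reagent, since partner, at 0.280 M, is charged higher than substrate at 0.14 M. In flask eta the evenly fed dose stands on average 6.00 s less, which by our reckoning leaves 9.00 s of growth and 0.457%. For the tanks our reckoning gives a count and no level: theta's average stay is 1.29 lifetimes and beta's 12.9, so beta's stay is the longer by far.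

The forecast puts beta first at 81.8%, then theta at 16%, delta at 1% and eta at 0.47%, saying of theta that “its growth rate barely beats washout”.

The simulation gives 0.468% for eta, 81.9% for beta, 16.3% for theta and 1.02% for delta, so beta leads. Beta leads through back-mixing and the longer stay: the same charge closed for 15 s gives 1.02% against 81.9%. At beta's tank concentrations, substrate 0.0138 M and partner 0.114 M, the lifetime has stretched to 150 s, matching the mean stay of 150 s. Flask eta left until 40 s counts 2.94 lifetimes after the same deduction for the feed, which reckons to 6.94%, and it reads 6.40%.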